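**Strategy.** The isoflavone is cut at the two bonds that tie its pyranone ring (ring C) to the phloroglucinol ring (ring A), O1–C8a and C4–C4a. Both end on neighbouring ring-A carbons, so ring A can enter as an aryne that is trapped first by an enolate oxygen and then, through the aryl anion so formed, by an ester carbonyl. One operation therefore closes ring C and fixes the 5,7-oxygen pattern. The aryne is released from a benzyl-protected ortho-silylaryl triflate. Its partner is the enol of a methyl α-formyl arylacetate that already carries the (S)-3-benzyloxy-2,2-dimethylchroman unit, its stereocentre set by asymmetric epoxidation. Hydrogenolysis then frees the four hydroxyls.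

Key step: step 11

Remark: 3,5-bis(benzyloxy)phenol is taken as a purchased material, and the α-formyl ester is handled as its enol tautomer, the form obtained on acidifying the condensation mixture.
Remark: chroman numbering (O1, C2 gem-dimethyl, C3 carbinol, C4 benzylic CH2) and isoflavone numbering (O1, C2, C3, C4, C4a–C8a) are used throughout; the target stereocentre is chroman C3, configuration (S).

**Step 1**
Reactants: 1 2-(benzyloxy)phenol
Product: 2 2-(benzyloxy)-4-bromophenol
Conditions: NBS (1.0 equiv), MeCN, −10 → 0 °C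
Reagents that add atoms: N-bromosuccinimide, O=C1CCC(=O)N1Br
Why: Electrophilic aromatic bromination in which the free hydroxyl, the strongest activator, should direct bromine para to itself, to the carbon that later becomes C6 of the chroman.

**Step 2**
Reactants: 2 2-(benzyloxy)-4-bromophenol; 3 3-chloro-3-methylbut-1-yne
Product: 4 2-(benzyloxy)-4-bromo-1-[(2-methylbut-3-yn-2-yl)oxy]benzene
Conditions: DBU, CuCl2·2H2O (cat.), MeCN, 0 °C → rt
Reagents that add atoms: none
Why: Copper-catalysed O-propargylation of a phenol with a tertiary propargylic chloride, the standard entry to aryl 1,1-dimethylpropargyl ethers.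

**Step 3**
Reactants: 4 2-(benzyloxy)-4-bromo-1-[(2-methylbut-3-yn-2-yl)oxy]benzene
Product: 7 8-(benzyloxy)-6-bromo-2,2-dimethyl-2H-chromene, via allenylphenol 5 (not isolated), via quinone methide 6 (not isolated)
Conditions: PhNEt2, 190 °C
Reagents that add atoms: none
Why: Aromatic propargyl Claisen rearrangement to the only free ortho carbon, followed by enolisation, 1,5-hydrogen shift and oxa-6π electrocyclisation, the classical thermal route to 2,2-dimethyl-2H-chromenes.

**Step 4**
Reactants: 7 8-(benzyloxy)-6-bromo-2,2-dimethyl-2H-chromene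
Product: 8 (3S,4S)-8-(benzyloxy)-6-bromo-3,4-epoxy-2,2-dimethylchromane
Conditions: (S,S)-Jacobsen (salen)Mn(III)Cl (4 mol%), 4-phenylpyridine N-oxide (cat.), aq. NaOCl (pH 11.3), CH2Cl2, 0 °C
Reagents that add atoms: sodium hypochlorite, [Na+].[O-]Cl
Why: Jacobsen–Katsuki epoxidation of a cis-configured 2,2-dimethylchromene, a privileged substrate class, in which the (S,S)-salen ligand should steer oxygen transfer to the face giving the (3S,4S)-epoxide, so the catalyst sets C3.

**Step 5**
Reactants: 8 (3S,4S)-8-(benzyloxy)-6-bromo-3,4-epoxy-2,2-dimethylchromane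
Product: 9 (S)-8-(benzyloxy)-6-bromo-2,2-dimethylchroman-3-ol
Conditions: LiAlH4, THF, 0 °C; Fieser work-up
Reagents that add atoms: none
Why: SN2 hydride opening of the epoxide at benzylic C4, which is activated and far less hindered than the neopentyl-like C3, leaves the C3–O bond untouched, so the (S) configuration should pass unchanged into the alcohol.

**Step 6**
Reactants: 9 (S)-8-(benzyloxy)-6-bromo-2,2-dimethylchroman-3-ol
Product: 10 (S)-3,8-bis(benzyloxy)-6-bromo-2,2-dimethylchromane
Conditions: NaH, BnBr, Bu4NI (cat.), DMF, 0 °C → rt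
Reagents that add atoms: benzyl bromide, BrCc1ccccc1
Why: Williamson etherification of the secondary alkoxide masks the alcohol against the later enolate and aryne chemistry with a group that leaves in the final hydrogenolysis together with the other three.

**Step 7**
Reactants: 10 (S)-3,8-bis(benzyloxy)-6-bromo-2,2-dimethylchromane; 11 methyl bromoacetate
Product: 13 methyl 2-[(S)-3,8-bis(benzyloxy)-2,2-dimethylchroman-6-yl]acetate, via Reformatsky reagent 12 (not isolated)
Conditions: Zn (TMSCl-activated), THF, 40 °C; then 10, Pd2(dba)3 (cat.), XPhos (cat.), THF, 65 °C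
Reagents that add atoms: none
Why: Palladium-catalysed Negishi-type coupling of an aryl bromide with a zinc ester enolate (acetate α-arylation) is mild, tolerates the ethers and should deliver the methyl arylacetate directly.

**Step 8**
Reactants: 13 methyl 2-[(S)-3,8-bis(benzyloxy)-2,2-dimethylchroman-6-yl]acetate; 14 methyl formate
Product: 15 methyl 2-[(S)-3,8-bis(benzyloxy)-2,2-dimethylchroman-6-yl]-3-hydroxyacrylate
Conditions: NaH, HCO2Me (excess), THF, 0 °C → rt; then aq. HCl
Reagents that add atoms: none
Why: Crossed Claisen condensation of the arylacetate enolate with non-enolisable methyl formate, driven by formation of the stabilised product enolate, should give the hydrogen-bonded enol on acidification without touching the remote C3 centre.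

**Step 9**
Reactants: 16 3,5-bis(benzyloxy)phenol
Product: 17 3,5-bis(benzyloxy)-2-bromophenol
Conditions: NBS (1.0 equiv), CH2Cl2, −78 °C
Reagents that add atoms: N-bromosuccinimide, O=C1CCC(=O)N1Br
Why: Electrophilic bromination of a phenol in a non-polar solvent at low temperature should favour the ortho position (two equivalent sites, hydrogen-bond delivery) over C4, which is flanked by two benzyloxy groups.

**Step 10**
Reactants: 17 3,5-bis(benzyloxy)-2-bromophenol
Product: 21 3,5-bis(benzyloxy)-2-(trimethylsilyl)phenyl trifluoromethanesulfonate, via aryl silyl ether 18 (not isolated), via aryllithium 19 (not isolated), via lithium phenoxide 20 (not isolated)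
Conditions: HMDS, THF, 70 °C, then evaporation; n-BuLi, THF, −78 °C; then Tf2O, −78 °C → rt
Reagents that add atoms: hexamethyldisilazane, C[Si](C)(C)N[Si](C)(C)C; trifluoromethanesulfonic anhydride, O=S(=O)(OS(=O)(=O)C(F)(F)F)C(F)(F)F
Why: O-silylation, bromine–lithium exchange, anionic 1,3 O→C silyl migration (retro-Brook rearrangement) and triflation of the resulting phenoxide form the standard sequence to ortho-silylaryl triflates, the exchange at −78 °C being faster than benzylic deprotonation.

**Step 11**
Reactants: 15 methyl 2-[(S)-3,8-bis(benzyloxy)-2,2-dimethylchroman-6-yl]-3-hydroxyacrylate; 21 3,5-bis(benzyloxy)-2-(trimethylsilyl)phenyl trifluoromethanesulfonate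
Product: 25 5,7-bis(benzyloxy)-3-[(S)-3,8-bis(benzyloxy)-2,2-dimethylchroman-6-yl]chromen-4-one, via sodium enolate 22 (not isolated), via aryne 23 (not isolated), via aryl anion 24 (not isolated)
Conditions: NaH (1.0 equiv), THF, 0 °C; then 21 (1.5 equiv), CsF (3 equiv), THF, 65 °C
Reagents that add atoms: none
Why: Proposed new method: fluoride removes the silyl group of 21 and triflate departs to give aryne 23, the oxygen of enolate 22 adds to the aryne carbon remote from the flanking benzyloxy group, and the aryl anion 24 thus placed beside that inductively withdrawing oxygen adds to the ester carbonyl and expels methoxide. The closest known reaction type is the fluoride-triggered aryne annulation of salicylate esters to xanthones (O-arylation followed by intramolecular acyl substitution), with the phenoxide here replaced by the oxygen of an acyclic formyl-ester enolate. The pyranone ring closes by 6-exo-trig attack of the aryl carbanion on the ester carbonyl, which forms C4–C4a after O1–C8a. No stereocentre is created, and the chroman C3 centre is remote from every reacting site and cannot epimerise. The step needs O- rather than C-arylation, the correct aryne regiochemistry and a cis arrangement of enolate oxygen and ester: the fully substituted aryl-bearing enolate carbon is shielded while the formyl-derived oxygen is exposed, the 3-benzyloxy group polarises the aryne, and sodium chelation between enolate oxygen and ester carbonyl in THF should hold the Z geometry while prior deprotonation removes the proton source that would quench 24.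

**Step 12**
Reactants: 25 5,7-bis(benzyloxy)-3-[(S)-3,8-bis(benzyloxy)-2,2-dimethylchroman-6-yl]chromen-4-one
Product: 26 5,7-dihydroxy-3-[(S)-3,8-dihydroxy-2,2-dimethylchroman-6-yl]chromen-4-one
Conditions: H2 (1 atm), Pd(OH)2/C, EtOAc–MeOH, rt
Reagents that add atoms: none
Why: Palladium-catalysed hydrogenolysis should cleave the three aryl benzyl ethers and the alkyl benzyl ether under conditions mild enough to spare the chromone double bond and the non-benzylic C3 carbinol centre.

**Compound list**
1 | 2-(benzyloxy)phenol | Oc1ccccc1OCc1ccccc1 | starting material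
2 | 2-(benzyloxy)-4-bromophenol | Oc1ccc(Br)cc1OCc1ccccc1 | intermediate
3 | 3-chloro-3-methylbut-1-yne | CC(C)(Cl)C#C | starting material
4 | 2-(benzyloxy)-4-bromo-1-[(2-methylbut-3-yn-2-yl)oxy]benzene | C#CC(C)(C)Oc1ccc(Br)cc1OCc1ccccc1 | intermediate
5 | 2-(benzyloxy)-4-bromo-6-(3-methylbuta-1,2-dien-1-yl)phenol | CC(C)=C=Cc1cc(Br)cc(OCc2ccccc2)c1O | intermediate
6 | 2-(benzyloxy)-4-bromo-6-(3-methylbut-2-en-1-ylidene)cyclohexa-2,4-dien-1-one | CC(C)=CC=C1C=C(Br)C=C(OCc2ccccc2)C1=O | intermediate
7 | 8-(benzyloxy)-6-bromo-2,2-dimethyl-2H-chromene | CC1(C)C=Cc2cc(Br)cc(OCc3ccccc3)c2O1 | intermediate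
8 | (3S,4S)-8-(benzyloxy)-6-bromo-3,4-epoxy-2,2-dimethylchromane | CC1(C)Oc2c(OCc3ccccc3)cc(Br)cc2[C@@H]2O[C@H]12 | intermediate
9 | (S)-8-(benzyloxy)-6-bromo-2,2-dimethylchroman-3-ol | CC1(C)Oc2c(OCc3ccccc3)cc(Br)cc2C[C@@H]1O | intermediate
10 | (S)-3,8-bis(benzyloxy)-6-bromo-2,2-dimethylchromane | CC1(C)Oc2c(OCc3ccccc3)cc(Br)cc2C[C@@H]1OCc1ccccc1 | intermediate
11 | methyl bromoacetate | COC(=O)CBr | starting material
12 | (2-methoxy-2-oxoethyl)zinc bromide | COC(=O)C[Zn]Br | intermediate
13 | methyl 2-[(S)-3,8-bis(benzyloxy)-2,2-dimethylchroman-6-yl]acetate | CC1(C)Oc2c(OCc3ccccc3)cc(CC(=O)OC)cc2C[C@@H]1OCc1ccccc1 | intermediate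
14 | methyl formate | COC=O | starting material
15 | methyl 2-[(S)-3,8-bis(benzyloxy)-2,2-dimethylchroman-6-yl]-3-hydroxyacrylate (enol of the α-formyl ester) | CC1(C)Oc2c(OCc3ccccc3)cc(C(=CO)C(=O)OC)cc2C[C@@H]1OCc1ccccc1 | intermediate
16 | 3,5-bis(benzyloxy)phenol | Oc1cc(OCc2ccccc2)cc(OCc2ccccc2)c1 | starting material
17 | 3,5-bis(benzyloxy)-2-bromophenol | Oc1cc(OCc2ccccc2)cc(OCc2ccccc2)c1Br | intermediate
18 | [3,5-bis(benzyloxy)-2-bromophenoxy]trimethylsilane | C[Si](C)(C)Oc1cc(OCc2ccccc2)cc(OCc2ccccc2)c1Br | intermediate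
19 | [2,4-bis(benzyloxy)-6-(trimethylsilyloxy)phenyl]lithium | C[Si](C)(C)Oc1cc(OCc2ccccc2)cc(OCc2ccccc2)c1[Li] | intermediate
20 | lithium 3,5-bis(benzyloxy)-2-(trimethylsilyl)phenoxide | [Li+].[O-]c1cc(OCc2ccccc2)cc(OCc2ccccc2)c1[Si](C)(C)C | intermediate
21 | 3,5-bis(benzyloxy)-2-(trimethylsilyl)phenyl trifluoromethanesulfonate | C[Si](C)(C)c1c(OCc2ccccc2)cc(OCc2ccccc2)cc1OS(=O)(=O)C(F)(F)F | intermediate
22 | sodium (Z)-2-[(S)-3,8-bis(benzyloxy)-2,2-dimethylchroman-6-yl]-3-methoxy-3-oxoprop-1-en-1-olate | CC1(C)Oc2c(OCc3ccccc3)cc(/C(=C/[O-])C(=O)OC)cc2C[C@@H]1OCc1ccccc1.[Na+] | intermediate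
23 | 3,5-bis(benzyloxy)benzyne (1,2-didehydro-3,5-bis(benzyloxy)benzene) | C1#CC(OCc2ccccc2)=CC(OCc2ccccc2)=C1 | intermediate
24 | methyl (Z)-3-[3,5-bis(benzyloxy)-2-sodiophenoxy]-2-[(S)-3,8-bis(benzyloxy)-2,2-dimethylchroman-6-yl]acrylate (aryl anion) | CC1(C)Oc2c(OCc3ccccc3)cc(/C(=C/Oc3cc(OCc4ccccc4)cc(OCc4ccccc4)[c-]3)C(=O)OC)cc2C[C@@H]1OCc1ccccc1.[Na+] | intermediate
25 | 5,7-bis(benzyloxy)-3-[(S)-3,8-bis(benzyloxy)-2,2-dimethylchroman-6-yl]chromen-4-one | CC1(C)Oc2c(OCc3ccccc3)cc(-c3coc4cc(OCc5ccccc5)cc(OCc5ccccc5)c4c3=O)cc2C[C@@H]1OCc1ccccc1 | intermediate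
26 | 5,7-dihydroxy-3-[(S)-3,8-dihydroxy-2,2-dimethylchroman-6-yl]chromen-4-one | CC1(C)Oc2c(O)cc(-c3coc4cc(O)cc(O)c4c3=O)cc2C[C@@H]1O | target

**Total step count:** 12
**Longest linear sequence:** 10 steps (steps 1–8, 11 and 12)

**Steps most likely to fail**

1. Step 11 (proposed new method). The enolate may be arylated at carbon and then follow the acyl-alkylation (C–C insertion) pathway. Arylation may also occur through the extended enolate geometry, which leaves the aryl anion out of reach of the ester so that it is merely protonated. Liberated methoxide may consume aryne. The fallback uses known chemistry, sets out from 10 and comes back at 25. Miyaura borylation of 10 (B2pin2, Pd(dppf)Cl2, KOAc, dioxane, 90 °C) should give 2-[(S)-3,8-bis(benzyloxy)-2,2-dimethylchroman-6-yl]-4,4,5,5-tetramethyl-1,3,2-dioxaborolane F1. Separately, purchased 2′,4′,6′-trihydroxyacetophenone would be dibenzylated at the two non-chelated hydroxyls (BnBr, K2CO3, acetone) to 1-[2,4-bis(benzyloxy)-6-hydroxyphenyl]ethan-1-one F2. Condensation with DMF dimethyl acetal would give (E)-1-[2,4-bis(benzyloxy)-6-hydroxyphenyl]-3-(dimethylamino)prop-2-en-1-one F3. Iodine in pyridine/CHCl3 would cyclise this to 5,7-bis(benzyloxy)-3-iodo-4H-chromen-4-one F4. Suzuki–Miyaura coupling of F1 with F4 (Pd(PPh3)4, K2CO3, DME–H2O, 80 °C) then forms the C3–aryl bond and arrives at 25.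

2. Step 12. The aliphatic benzyl ether may cleave slowly, and during the longer exposure the pyranone C2=C3 bond may be over-reduced, or debenzylation may stop short. The fallback sets out from 25 and comes back at 26. It replaces reductive cleavage by Lewis-acid ether cleavage with a cation scavenger (BCl3, pentamethylbenzene, CH2Cl2, −78 °C), a bond-breaking mode that cannot touch the C2=C3 bond. No new compound is made.

3. Step 9. Site selectivity of the bromination may be poor, with attack at C4 between the two benzyloxy groups or double bromination. The fallback sets out from 16 and comes back at 21, replacing electrophilic substitution by directed ortho-metalation. Isopropyl isocyanate and Et3N in CH2Cl2 should give 3,5-bis(benzyloxy)phenyl N-isopropylcarbamate F5. In-situ N-silylation (TBSOTf, TMEDA), lithiation with n-BuLi/TMEDA at −78 °C at the carbon between the carbamate and a benzyloxy group, and a TMSCl quench would give 3,5-bis(benzyloxy)-2-(trimethylsilyl)phenyl N-isopropylcarbamate F6. Carbamate cleavage with DBU/Et2NH in MeCN and triflation of the phenoxide with PhNTf2 in the same flask returns to 21.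

**Further compounds**
F1 | step 11 | 2-[(S)-3,8-bis(benzyloxy)-2,2-dimethylchroman-6-yl]-4,4,5,5-tetramethyl-1,3,2-dioxaborolane | CC1(C)Oc2c(OCc3ccccc3)cc(B3OC(C)(C)C(C)(C)O3)cc2C[C@@H]1OCc1ccccc1
F2 | step 11 | 1-[2,4-bis(benzyloxy)-6-hydroxyphenyl]ethan-1-one | CC(=O)c1c(O)cc(OCc2ccccc2)cc1OCc1ccccc1
F3 | step 11 | (E)-1-[2,4-bis(benzyloxy)-6-hydroxyphenyl]-3-(dimethylamino)prop-2-en-1-one | CN(C)/C=C/C(=O)c1c(O)cc(OCc2ccccc2)cc1OCc1ccccc1
F4 | step 11 | 5,7-bis(benzyloxy)-3-iodo-4H-chromen-4-one | O=c1c(I)coc2cc(OCc3ccccc3)cc(OCc3ccccc3)c12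
F0 | step 12 | none | none
F5 | step 9 | 3,5-bis(benzyloxy)phenyl N-isopropylcarbamate | CC(C)NC(=O)Oc1cc(OCc2ccccc2)cc(OCc2ccccc2)c1
F6 | step 9 | 3,5-bis(benzyloxy)-2-(trimethylsilyl)phenyl N-isopropylcarbamate | CC(C)NC(=O)Oc1cc(OCc2ccccc2)cc(OCc2ccccc2)c1[Si](C)(C)C
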